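The constants I could read from the two earlier runs were rates, so I reckoned in rates, as fractions of the charged substrate per hour. Reagent in the second phase reaches the first phase, substrate becomes target there, and target is later lost.

| setting | Monday's | Wednesday's | green | ochre | amber | blue |
|---|---|---|---|---|---|---|
| substrate | 39 mM | 39 mM | 39 mM | 39 mM | 39 mM | 39 mM |
| reagent in the second phase | 46 mM | 1600 mM | 40.0 mM | 120 mM | 300 mM | 1000 mM |
| remark | run made earlier | run made earlier |  |  |  |  |
| time |  |  | 12 h | 12 h | 12 h | 12 h |
| volume of the second phase over the first |  |  | 2.0 | 2.0 | 2.0 | 2.0 |

- Monday's (time / h: target / %): 0.833: 1; 2.00: 4; 4.00: 9; 6.00: 7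
- Wednesday's (time / h: target / %): 0.500: 9; 1.00: 24; 2.50: 48; 6.00: 37

(readings scatter by 1.5 percentage points)

- in the second phase: reagent in the second phase; everything else is in the first
- charges count per volume of the first phase; a concentration in a rate is the amount of a species over the volume of its own phase; every rate counts per litre of the first phase
- the earlier runs hold the two phases in the same ratio of volumes as the flask asked about
- "hardly changes" means that all values lie within two and a half points (for a concentration: within two and a half percent of the largest)

- amount of target at the end, in percent of the substrate charged for green, ochre, amber, blue, in this order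
- the course of these numbers from the first flask to the last (rises, then falls / rises all the way / falls all the way / hardly changes / falls, then rises)

I called R the early rate: target read over time while it still climbed. Wednesday's flask had R = 0.240 h⁻¹ up to 1.00 h. It then slowed to 0.160 h⁻¹, a factor 0.667, up to 2.50 h. After that the net rate became a loss of 0.0314 h⁻¹. Control therefore changed hands near that top reading of 48%.

I carried the peak clock Θ, the early rate times the time of that crossing: 60.0%. I assumed that formation and loss speed up together, so that any flask crosses when R times its time reaches Θ.

Monday's flask stepped from 9% to 7% at its last reading, against a scatter of 1.5 percentage points, so I counted it as still climbing and took R from that last reading, where the scatter weighs least on a rate: 0.0117 h⁻¹. The two rates gave R growing as reagent to the power n = 0.852.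

At 12 h the clocks came to 12.4% for green, 31.7% for ochre, 69.2% for amber and 193% for blue. I expected green and ochre to stand near their clocks, since both clocks stayed below Θ, and amber near Wednesday's top reading. Blue's clock ran further than Wednesday's at its last reading, 144%, so I put blue below 37%.

The forecast gave 7.5%, 16%, 19% and 13%, rises, then falls, holding that “loss seems independent of reagent”.

The flasks gave 13.8%, 33.2%, 49.6% and 21.4%, rises, then falls, with the row turning at 340 mM.

    reagent in the reaction phase + target → over-reacted product (k = 0.00310 L mol⁻¹ s⁻¹)
    reagent in the reaction phase ⇌ reagent in the second phase, rate k2*([reagent in the reaction phase] - [reagent in the second phase]/K2) per volume of the first phase (partition coefficient = 17.0, kL = 3.00 × 10⁻⁴ s⁻¹)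
    2 reagent in the reaction phase → self-condensation product (k = 0.00270 L mol⁻¹ s⁻¹)
    substrate + reagent in the reaction phase → target (k = 0.00620 L mol⁻¹ s⁻¹)

In green at 5.33 h, the step to target used reagent in the reaction phase 29 times as fast as the step to over-reacted product, the momentary selectivity of a flask whose clock stood below Θ; at the end green held target 13.8% against over-reacted product 0.552%. Blue's clock reached Θ at 3.73 h. At 6.00 h blue held target 47.4% and over-reacted product 37.7%, and at 12.0 h it held target 21.4% and over-reacted product 77.1%.

The numbers in the tables are calculated for an exercise; scatter was added.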